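The indane is cut at C1–C7a. C3 carries two rings with the same 2,4-dioxygenation, the pendant 2,4-dihydroxyphenyl group and the fused benzo ring (C3a–C7a, oxygen on C4 and C6), so both are introduced as one symmetric bis(2,4-dibenzyloxyphenyl)methyl group. The precursor is an open-chain alkyne in which C2, set by an oxazolidinone-controlled alkylation, bears this benzhydryl group, the 3,5-dibenzyloxyphenyl ring and a triple bond C1≡C8 capped by the guaiacyl ring. Palladium-carboxylate C–H activation at C7a, which is meta to both oxygens and closed to Friedel–Crafts chemistry, then adds one of the two diastereotopic rings syn across the alkyne, closing the five-membered ring, creating C3 and fixing the E alkene in one operation.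

Key step: step 12

Remark: indane numbering is used for all intermediates (C1 = future alkylidene carbon, C2, C3, C3a, C4–C7, C7a) and the exocyclic methine carbon is called C8; the CIP descriptor of C2 changes along the route (S, R, S) through ranking only, the spatial arrangement stays the same; compounds 1, 4, 7 and 18 are taken as commercial; Bn = benzyl.

Step 1
Reactants: 1 methyl (3,5-dihydroxyphenyl)acetate
Product: 3 [3,5-bis(benzyloxy)phenyl]acetic acid, via methyl [3,5-bis(benzyloxy)phenyl]acetate 2 (not isolated)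
Conditions: BnBr (2.3 equiv), K2CO3, DMF, 60 °C; then 2 M aq NaOH, MeOH, 60 °C; then aq HCl to pH 2
Reagents that add atoms: benzyl bromide (BrCc1ccccc1); sodium hydroxide ([Na+].[OH-])
Why: Williamson etherification of both phenols followed by saponification of the methyl ester in the same flask, which also destroys excess benzyl bromide, should give the acid on acidification.

Step 2
Reactants: 3 [3,5-bis(benzyloxy)phenyl]acetic acid; 4 (4S)-4-benzyl-1,3-oxazolidin-2-one
Product: 6 (4S)-4-benzyl-3-{[3,5-bis(benzyloxy)phenyl]acetyl}-1,3-oxazolidin-2-one, via pivalic mixed anhydride 5 (not isolated)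
Conditions: PivCl, Et3N, THF, −20 °C; then 4, LiCl, −20 °C → rt
Reagents that add atoms: none
Why: N-acylation of the oxazolidinone by the mixed pivalic anhydride under LiCl/Et3N activation is a standard one-flask method in which the bulky tert-butyl group directs attack to the arylacetyl carbonyl.

Step 3
Reactants: 7 2,2',4,4'-tetrahydroxybenzophenone
Product: 8 2,2',4,4'-tetrakis(benzyloxy)benzophenone
Conditions: BnBr (5 equiv), K2CO3 (6 equiv), DMF, 80 °C
Reagents that add atoms: benzyl bromide (BrCc1ccccc1)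
Why: Fourfold Williamson etherification, with excess reagent and heat to overcome the hydrogen bond of the two ortho phenols to the ketone.

Step 4
Reactants: 8 2,2',4,4'-tetrakis(benzyloxy)benzophenone
Product: 10 bis[2,4-bis(benzyloxy)phenyl]methyl methyl ether, via bis[2,4-bis(benzyloxy)phenyl]methanol 9 (not isolated)
Conditions: NaBH4, THF/MeOH, 50 °C until hydride is consumed; then HCl in MeOH (to pH 2), 0 °C → rt; NaHCO3 work-up
Reagents that add atoms: methanol (CO)
Why: Borohydride reduction of the diaryl ketone gives a benzhydrol whose cation is stabilised by four alkoxy groups, so that acidic methanol converts it into the methyl ether by SN1 etherification once no hydride is left to reduce the cation.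

Step 5
Reactants: 6 (4S)-4-benzyl-3-{[3,5-bis(benzyloxy)phenyl]acetyl}-1,3-oxazolidin-2-one; 10 bis[2,4-bis(benzyloxy)phenyl]methyl methyl ether
Product: 12 (4S)-4-benzyl-3-{(2S)-2-[3,5-bis(benzyloxy)phenyl]-3,3-bis[2,4-bis(benzyloxy)phenyl]propanoyl}-1,3-oxazolidin-2-one, via chlorotitanium Z-enolate 11 (not isolated)
Conditions: TiCl4 (1.1 equiv), i-Pr2NEt (1.2 equiv), CH2Cl2, −78 → 0 °C; then 10 (1.2 equiv), −78 → −20 °C; aq NH4Cl
Reagents that add atoms: none
Why: SN1-type alkylation of a chelated titanium enolate of an N-acyl oxazolidinone, in which the Lewis-acidic enolate complex ionises the ether and the bis(2,4-dibenzyloxyphenyl)methyl cation is captured on the face of the Z-enolate opposite to the 4-benzyl group, forming C2–C3 and setting C2 (S) while C3 stays achiral because its two rings are identical.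

Step 6
Reactants: 12 (4S)-4-benzyl-3-{(2S)-2-[3,5-bis(benzyloxy)phenyl]-3,3-bis[2,4-bis(benzyloxy)phenyl]propanoyl}-1,3-oxazolidin-2-one
Product: 13 (2S)-2-[3,5-bis(benzyloxy)phenyl]-3,3-bis[2,4-bis(benzyloxy)phenyl]propan-1-ol
Conditions: LiBH4, H2O (1.1 equiv), Et2O/THF, 0 °C → rt
Reagents that add atoms: none
Why: Reductive cleavage of the imide at the exocyclic carbonyl by LiBH4 should give the primary alcohol without touching C2 and return the auxiliary.

Step 7
Reactants: 13 (2S)-2-[3,5-bis(benzyloxy)phenyl]-3,3-bis[2,4-bis(benzyloxy)phenyl]propan-1-ol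
Product: 14 (2S)-2-[3,5-bis(benzyloxy)phenyl]-3,3-bis[2,4-bis(benzyloxy)phenyl]propanal
Conditions: Dess–Martin periodinane, NaHCO3, CH2Cl2, 0 °C; used crude at once
Reagents that add atoms: none
Why: Dess–Martin oxidation under bicarbonate buffer is fast and non-basic, so the enolisable α-aryl aldehyde should form without epimerisation at C2.

Step 8
Reactants: 14 (2S)-2-[3,5-bis(benzyloxy)phenyl]-3,3-bis[2,4-bis(benzyloxy)phenyl]propanal
Product: 15 (3R)-3-[3,5-bis(benzyloxy)phenyl]-4,4-bis[2,4-bis(benzyloxy)phenyl]-1,1-dibromobut-1-ene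
Conditions: CBr4, PPh3, Zn dust, CH2Cl2, rt (ylide preformed); then 14, 0 °C → rt
Reagents that add atoms: carbon tetrabromide (BrC(Br)(Br)Br)
Why: Ramirez dibromoolefination (first half of the Corey–Fuchs sequence) with the zinc-modified ylide runs under neutral conditions that the α-aryl aldehyde and the benzyl ethers should tolerate.

Step 9
Reactants: 15 (3R)-3-[3,5-bis(benzyloxy)phenyl]-4,4-bis[2,4-bis(benzyloxy)phenyl]-1,1-dibromobut-1-ene
Product: 17 (3R)-3-[3,5-bis(benzyloxy)phenyl]-4,4-bis[2,4-bis(benzyloxy)phenyl]but-1-yne, via lithium acetylide 16 (not isolated)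
Conditions: n-BuLi (2.05 equiv), THF, −78 °C; aq NH4Cl at −78 °C
Reagents that add atoms: none
Why: Second half of the Corey–Fuchs sequence, in which bromine–lithium exchange, Fritsch–Buttenberg–Wiechell 1,2-hydrogen shift and deprotonation give the acetylide, while an exactly measured base charge and a cold quench should leave the propargylic, benzylic C2–H untouched.

Step 10
Reactants: 18 4-iodo-2-methoxyphenol
Product: 19 1-(benzyloxy)-4-iodo-2-methoxybenzene
Conditions: BnBr, K2CO3, acetone, reflux
Reagents that add atoms: benzyl bromide (BrCc1ccccc1)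
Why: Williamson etherification of the single phenol.

Step 11
Reactants: 17 (3R)-3-[3,5-bis(benzyloxy)phenyl]-4,4-bis[2,4-bis(benzyloxy)phenyl]but-1-yne; 19 1-(benzyloxy)-4-iodo-2-methoxybenzene
Product: 20 1-(benzyloxy)-4-{(3S)-3-[3,5-bis(benzyloxy)phenyl]-4,4-bis[2,4-bis(benzyloxy)phenyl]but-1-yn-1-yl}-2-methoxybenzene
Conditions: PdCl2(PPh3)2 (3 mol %), CuI (5 mol %), Et3N/THF, degassed, rt → 40 °C
Reagents that add atoms: none
Why: Sonogashira coupling of the terminal alkyne with the aryl iodide near room temperature is mild enough for the propargylic stereocentre and forms the C8–aryl bond.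

Step 12
Reactants: 20 1-(benzyloxy)-4-{(3S)-3-[3,5-bis(benzyloxy)phenyl]-4,4-bis[2,4-bis(benzyloxy)phenyl]but-1-yn-1-yl}-2-methoxybenzene
Product: 21 (1E,2S,3S)-4,6-bis(benzyloxy)-1-[4-(benzyloxy)-3-methoxybenzylidene]-2-[3,5-bis(benzyloxy)phenyl]-3-[2,4-bis(benzyloxy)phenyl]-2,3-dihydro-1H-indene
Conditions: Pd(OAc)2 (10 mol %), 1,1′-bis(diisopropylphosphino)ferrocene (12 mol %), PivOH (30 mol %), toluene, 100 °C
Reagents that add atoms: none
Why: Proposed new method: divalent palladium carboxylate bound to the alkyne should cleave the C7a–H bond of one 2,4-dibenzyloxyphenyl ring by concerted metalation–deprotonation, the aryl–palladium bond then adds syn across C1≡C8 and pivalic acid cleaves the C8–Pd bond, so that C7a and the new hydrogen end up cis and the guaiacyl ring trans to C7a (E); the sequence hydropalladation, C–H cleavage through a six-membered palladacycle and reductive elimination would give the same product. The closest known reaction types are the Pd(OAc)2-catalysed syn 5-exo-dig hydroarylation of o-alkynylbiaryls that runs by C–H activation and the desymmetrising C–H alkenylation of gem-diaryl vinyl triflates to 1-methyleneindanes under zerovalent palladium; untested are the flexible sp3 tether and the choice between two rings on one carbon by a neighbouring stereocentre. The only ring formed, the five-membered ring C1–C2–C3–C3a–C7a, closes at C1–C7a in the 5-exo-dig mode, since a 6-endo closure is not open to a syn carbopalladation. C3 becomes a stereocentre when one of its two rings is annulated and is controlled by C2: C–H palladation is reversible, and insertion should be faster through the envelope transition state in which the spectator aryl on C3 lies trans to the C2 aryl, which itself turns pseudoaxial to avoid the guaiacyl-bearing C8; the matched enantiomer of an N-acyl amino acid used in place of pivalic acid can reinforce this choice. The step needs site selectivity for C7a–H and selectivity between the diastereotopic rings: C7a–H is the only C–H from which a five-membered ring can form (the C2 aryl could close only 4-exo or 5-endo), and because C7a is meta to both benzyloxy groups it is inert to electrophilic alkyne hydroarylation yet accessible to carboxylate-assisted metalation. Alkene migration into the ring through a palladium hydride is the side process to watch and is limited by the acid additive and by stopping at full conversion.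

Step 13
Reactants: 21 (1E,2S,3S)-4,6-bis(benzyloxy)-1-[4-(benzyloxy)-3-methoxybenzylidene]-2-[3,5-bis(benzyloxy)phenyl]-3-[2,4-bis(benzyloxy)phenyl]-2,3-dihydro-1H-indene
Product: 22 (1E,2S,3S)-2-(3,5-dihydroxyphenyl)-3-(2,4-dihydroxyphenyl)-1-(4-hydroxy-3-methoxybenzylidene)-2,3-dihydro-1H-indene-4,6-diol (CNP0122890.1)
Conditions: BCl3 (14 equiv, 1 M in CH2Cl2), pentamethylbenzene (21 equiv), CH2Cl2, −78 °C; CHCl3/MeOH quench at −78 °C
Reagents that add atoms: none
Why: Lewis-acid debenzylation with BCl3 and pentamethylbenzene as a non-basic benzyl cation scavenger should cleave all seven aryl benzyl ethers at −78 °C, where the aryl methyl ether and the trisubstituted alkene survive, and the cold methanol quench limits exposure of the arylidene indane to HCl so that neither alkene migration nor Friedel–Crafts closure of the C2 aryl onto C8 should occur.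

Compound list
1 | methyl (3,5-dihydroxyphenyl)acetate | COC(=O)Cc1cc(O)cc(O)c1 | starting material
2 | methyl [3,5-bis(benzyloxy)phenyl]acetate | COC(=O)Cc1cc(OCc2ccccc2)cc(OCc2ccccc2)c1 | intermediate
3 | [3,5-bis(benzyloxy)phenyl]acetic acid | OC(=O)Cc1cc(OCc2ccccc2)cc(OCc2ccccc2)c1 | intermediate
4 | (4S)-4-benzyl-1,3-oxazolidin-2-one | O=C1N[C@@H](Cc2ccccc2)CO1 | starting material
5 | [3,5-bis(benzyloxy)phenyl]acetic pivalic anhydride | CC(C)(C)C(=O)OC(=O)Cc1cc(OCc2ccccc2)cc(OCc2ccccc2)c1 | intermediate
6 | (4S)-4-benzyl-3-{[3,5-bis(benzyloxy)phenyl]acetyl}-1,3-oxazolidin-2-one | O=C(Cc1cc(OCc2ccccc2)cc(OCc2ccccc2)c1)N1C(=O)OC[C@@H]1Cc1ccccc1 | intermediate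
7 | 2,2',4,4'-tetrahydroxybenzophenone | O=C(c1ccc(O)cc1O)c1ccc(O)cc1O | starting material
8 | 2,2',4,4'-tetrakis(benzyloxy)benzophenone | O=C(c1ccc(OCc2ccccc2)cc1OCc1ccccc1)c1ccc(OCc2ccccc2)cc1OCc1ccccc1 | intermediate
9 | bis[2,4-bis(benzyloxy)phenyl]methanol | OC(c1ccc(OCc2ccccc2)cc1OCc1ccccc1)c1ccc(OCc2ccccc2)cc1OCc1ccccc1 | intermediate
10 | bis[2,4-bis(benzyloxy)phenyl]methyl methyl ether | COC(c1ccc(OCc2ccccc2)cc1OCc1ccccc1)c1ccc(OCc2ccccc2)cc1OCc1ccccc1 | intermediate
11 | trichlorotitanium Z-enolate of 6 | Cl[Ti](Cl)(Cl)O/C(=C\c1cc(OCc2ccccc2)cc(OCc2ccccc2)c1)N1C(=O)OC[C@@H]1Cc1ccccc1 | intermediate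
12 | (4S)-4-benzyl-3-{(2S)-2-[3,5-bis(benzyloxy)phenyl]-3,3-bis[2,4-bis(benzyloxy)phenyl]propanoyl}-1,3-oxazolidin-2-one | O=C(N1C(=O)OC[C@@H]1Cc1ccccc1)[C@H](c1cc(OCc2ccccc2)cc(OCc2ccccc2)c1)C(c1ccc(OCc2ccccc2)cc1OCc1ccccc1)c1ccc(OCc2ccccc2)cc1OCc1ccccc1 | intermediate
13 | (2S)-2-[3,5-bis(benzyloxy)phenyl]-3,3-bis[2,4-bis(benzyloxy)phenyl]propan-1-ol | OC[C@H](c1cc(OCc2ccccc2)cc(OCc2ccccc2)c1)C(c1ccc(OCc2ccccc2)cc1OCc1ccccc1)c1ccc(OCc2ccccc2)cc1OCc1ccccc1 | intermediate
14 | (2S)-2-[3,5-bis(benzyloxy)phenyl]-3,3-bis[2,4-bis(benzyloxy)phenyl]propanal | O=C[C@H](c1cc(OCc2ccccc2)cc(OCc2ccccc2)c1)C(c1ccc(OCc2ccccc2)cc1OCc1ccccc1)c1ccc(OCc2ccccc2)cc1OCc1ccccc1 | intermediate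
15 | (3R)-3-[3,5-bis(benzyloxy)phenyl]-4,4-bis[2,4-bis(benzyloxy)phenyl]-1,1-dibromobut-1-ene | BrC(Br)=C[C@H](c1cc(OCc2ccccc2)cc(OCc2ccccc2)c1)C(c1ccc(OCc2ccccc2)cc1OCc1ccccc1)c1ccc(OCc2ccccc2)cc1OCc1ccccc1 | intermediate
16 | lithium acetylide of 17 | [Li]C#C[C@H](c1cc(OCc2ccccc2)cc(OCc2ccccc2)c1)C(c1ccc(OCc2ccccc2)cc1OCc1ccccc1)c1ccc(OCc2ccccc2)cc1OCc1ccccc1 | intermediate
17 | (3R)-3-[3,5-bis(benzyloxy)phenyl]-4,4-bis[2,4-bis(benzyloxy)phenyl]but-1-yne | C#C[C@H](c1cc(OCc2ccccc2)cc(OCc2ccccc2)c1)C(c1ccc(OCc2ccccc2)cc1OCc1ccccc1)c1ccc(OCc2ccccc2)cc1OCc1ccccc1 | intermediate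
18 | 4-iodo-2-methoxyphenol | COc1cc(I)ccc1O | starting material
19 | 1-(benzyloxy)-4-iodo-2-methoxybenzene | COc1cc(I)ccc1OCc1ccccc1 | intermediate
20 | 1-(benzyloxy)-4-{(3S)-3-[3,5-bis(benzyloxy)phenyl]-4,4-bis[2,4-bis(benzyloxy)phenyl]but-1-yn-1-yl}-2-methoxybenzene | COc1cc(C#C[C@H](c2cc(OCc3ccccc3)cc(OCc3ccccc3)c2)C(c2ccc(OCc3ccccc3)cc2OCc2ccccc2)c2ccc(OCc3ccccc3)cc2OCc2ccccc2)ccc1OCc1ccccc1 | intermediate
21 | (1E,2S,3S)-4,6-bis(benzyloxy)-1-[4-(benzyloxy)-3-methoxybenzylidene]-2-[3,5-bis(benzyloxy)phenyl]-3-[2,4-bis(benzyloxy)phenyl]-2,3-dihydro-1H-indene | COc1cc(/C=C2/c3cc(OCc4ccccc4)cc(OCc4ccccc4)c3[C@H](c3ccc(OCc4ccccc4)cc3OCc3ccccc3)[C@H]2c2cc(OCc3ccccc3)cc(OCc3ccccc3)c2)ccc1OCc1ccccc1 | intermediate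
22 | (1E,2S,3S)-2-(3,5-dihydroxyphenyl)-3-(2,4-dihydroxyphenyl)-1-(4-hydroxy-3-methoxybenzylidene)-2,3-dihydro-1H-indene-4,6-diol (CNP0122890.1) | COc1cc(/C=C2/c3cc(O)cc(O)c3[C@H](c3ccc(O)cc3O)[C@H]2c2cc(O)cc(O)c2)ccc1O | target

Total step count: 13. Longest linear sequence: 10 steps (steps 1, 2, 5, 6, 7, 8, 9, 11, 12, 13; the branch through steps 3 and 4 is equally long).

Steps most likely to fail

Step 12. The catalyst may fail to engage the unactivated C7a–H across a flexible tether, may choose between the two diastereotopic rings without useful preference, or may move the new alkene into the ring through a palladium hydride. Fallback with known chemistry: setting out from terminal alkyne 17, α-selective hydroalumination catalysed by NiCl2(dppp) (dppp = 1,3-bis(diphenylphosphino)propane) with i-Bu2AlH in THF and bromination of the alkenylalane with N-bromosuccinimide would give (3S)-3-[3,5-bis(benzyloxy)phenyl]-4,4-bis[2,4-bis(benzyloxy)phenyl]-2-bromobut-1-ene F1. Intramolecular C–H alkenylation under zerovalent palladium (Pd2(dba)3, PCy3·HBF4 or a phosphoramidite of the matched hand, PivOH, Cs2CO3, DMA, 80 °C), the established way from gem-diaryl vinyl electrophiles to 1-methyleneindanes, would then close C1–C7a to (2S,3S)-4,6-bis(benzyloxy)-2-[3,5-bis(benzyloxy)phenyl]-3-[2,4-bis(benzyloxy)phenyl]-1-methylidene-2,3-dihydro-1H-indene F2. Heck arylation of F2 with aryl iodide 19 (Pd(OAc)2, P(o-tol)3, Et3N, DMF, 90 °C) would place the guaiacyl ring on C8 and come back to the route at 21; the E isomer should be favoured because the new aryl group avoids the peri hydrogen on C7.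

Step 5. Capture of a hindered, highly stabilised cation by a hindered enolate may be slow, so that self-arylation of ether 10 at its activated ring positions and Lewis-acid loss of benzyl ethers take over. Fallback: setting out from imide 6, the same titanium enolate (TiCl4, i-Pr2NEt, CH2Cl2, 0 °C) is alkylated with trimethyl orthoformate, a small SN1 electrophile, to give (4S)-4-benzyl-3-{(2R)-2-[3,5-bis(benzyloxy)phenyl]-3,3-dimethoxypropanoyl}-1,3-oxazolidin-2-one F3 with the same facial sense. Double Friedel–Crafts arylation of the acetal carbon with 1,3-bis(benzyloxy)benzene (3 equiv, Bi(OTf)3 5 mol %, CH2Cl2, 0 °C), which reacts at its C4 position, then builds both identical rings on C3 and comes back to the route at 12.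

Step 6. Hydride may attack the ring carbamate carbonyl in place of the shielded exocyclic carbonyl and open the auxiliary. Fallback: setting out from 12, lithium ethanethiolate (EtSH, n-BuLi, THF, 0 °C), a small nucleophile suited to hindered imides, should give S-ethyl (2S)-2-[3,5-bis(benzyloxy)phenyl]-3,3-bis[2,4-bis(benzyloxy)phenyl]propanethioate F4. Partial reduction of F4 with i-Bu2AlH (CH2Cl2, −78 °C) then leads directly to aldehyde 14, where the route is rejoined without the separate oxidation.

Further compounds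
F1 | step 12 | (3S)-3-[3,5-bis(benzyloxy)phenyl]-4,4-bis[2,4-bis(benzyloxy)phenyl]-2-bromobut-1-ene | C=C(Br)[C@H](c1cc(OCc2ccccc2)cc(OCc2ccccc2)c1)C(c1ccc(OCc2ccccc2)cc1OCc1ccccc1)c1ccc(OCc2ccccc2)cc1OCc1ccccc1
F2 | step 12 | (2S,3S)-4,6-bis(benzyloxy)-2-[3,5-bis(benzyloxy)phenyl]-3-[2,4-bis(benzyloxy)phenyl]-1-methylidene-2,3-dihydro-1H-indene | C=C1c2cc(OCc3ccccc3)cc(OCc3ccccc3)c2[C@H](c2ccc(OCc3ccccc3)cc2OCc2ccccc2)[C@H]1c1cc(OCc2ccccc2)cc(OCc2ccccc2)c1
F3 | step 5 | (4S)-4-benzyl-3-{(2R)-2-[3,5-bis(benzyloxy)phenyl]-3,3-dimethoxypropanoyl}-1,3-oxazolidin-2-one | O=C(N1C(=O)OC[C@@H]1Cc1ccccc1)[C@H](c1cc(OCc2ccccc2)cc(OCc2ccccc2)c1)C(OC)OC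
F4 | step 6 | S-ethyl (2S)-2-[3,5-bis(benzyloxy)phenyl]-3,3-bis[2,4-bis(benzyloxy)phenyl]propanethioate | CCSC(=O)[C@H](c1cc(OCc2ccccc2)cc(OCc2ccccc2)c1)C(c1ccc(OCc2ccccc2)cc1OCc1ccccc1)c1ccc(OCc2ccccc2)cc1OCc1ccccc1
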